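**Retrosynthetic overview**
- The target comes from its 5‑O‑MOM ether by mild acid hydrolysis. That (2S)‑ether is the unreacted enantiomer of the racemic flavanone in a Noyori‑type transfer‑hydrogenation kinetic resolution.
- The pyranone (C) ring is the only ring made. It closes by intramolecular oxa‑Michael addition of a 2'‑hydroxychalcone through its single free phenol, which fixes the side chain at C8.
- Key C–C bond (C2–C3): the chalcone comes from the fully substituted A‑ring methyl ketone and benzaldehyde by intermolecular Claisen–Schmidt aldol condensation.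
- The 3‑hydroxy‑3‑methylbutyl chain comes from an aryl iodide and 2‑methylbut‑3‑yn‑2‑ol (Sonogashira, then hydrogenation, which also frees the cyclising phenol).
- The aryl iodide comes from phloroacetophenone by 4‑O‑methylation, mono‑MOM protection, ortho‑iodination and benzylation. Rings A and B are bought; ring C is formed last.

Assumption: phloroacetophenone is used as its commercial monohydrate (dried before use); the target SMILES is read as the (2S)‑flavanone.

**Step 1**
Reactants: 1 1-(2,4,6-trihydroxyphenyl)ethanone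
Product: 2 1-(2,6-dihydroxy-4-methoxyphenyl)ethanone
Conditions: Me2SO4 (1.0 equiv), K2CO3 (1.0 equiv), acetone, reflux, 4 h; chromatography
Reagents that add atoms: dimethyl sulfate, COS(=O)(=O)OC
Why: Williamson O‑methylation, selective because the 4‑OH is the only phenol not hydrogen‑bonded to the acetyl carbonyl and is the most acidic, so one equivalent of base and electrophile alkylates it first (the dimethyl ether by‑product is separated).

**Step 2**
Reactants: 2 1-(2,6-dihydroxy-4-methoxyphenyl)ethanone
Product: 3 1-[2-hydroxy-4-methoxy-6-(methoxymethoxy)phenyl]ethanone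
Conditions: MOMCl (1.1 equiv), K2CO3 (1.5 equiv), acetone, 0 °C → rt
Reagents that add atoms: chloromethyl methyl ether, COCCl
Why: Williamson‑type MOM protection of one of two equivalent phenols; after the first alkylation the remaining OH is locked in a strong hydrogen bond to the carbonyl and does not react with a slight excess of reagent.

**Step 3**
Reactants: 3 1-[2-hydroxy-4-methoxy-6-(methoxymethoxy)phenyl]ethanone
Product: 4 1-[2-hydroxy-3-iodo-4-methoxy-6-(methoxymethoxy)phenyl]ethanone
Conditions: BnMe3N+ ICl2− (1.05 equiv), NaHCO3 (3 equiv), CH2Cl2/MeOH (5:2), rt, dark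
Reagents that add atoms: benzyltrimethylammonium dichloroiodate, C[N+](C)(C)Cc1ccccc1.Cl[I-]Cl
Why: Electrophilic aromatic iodination in which the free chelated phenol directs iodine to its only open ortho position (C3), the usual outcome for 2‑hydroxy‑4,6‑dialkoxyacetophenones with this reagent, while the bicarbonate buffer protects the MOM acetal.

**Step 4**
Reactants: 4 1-[2-hydroxy-3-iodo-4-methoxy-6-(methoxymethoxy)phenyl]ethanone
Product: 5 1-[2-(benzyloxy)-3-iodo-4-methoxy-6-(methoxymethoxy)phenyl]ethanone
Conditions: BnBr (1.3 equiv), K2CO3 (2 equiv), DMF, 60 °C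
Reagents that add atoms: benzyl bromide, BrCc1ccccc1
Why: Williamson benzylation of the hindered phenoxide in DMF, which masks the ortho‑OH so that the following alkyne coupling cannot cyclise to a benzofuran.

**Step 5**
Reactants: 5 1-[2-(benzyloxy)-3-iodo-4-methoxy-6-(methoxymethoxy)phenyl]ethanone + 6 2-methylbut-3-yn-2-ol
Product: 7 1-[2-(benzyloxy)-3-(3-hydroxy-3-methylbut-1-yn-1-yl)-4-methoxy-6-(methoxymethoxy)phenyl]ethanone
Conditions: 6 (2 equiv), PdCl2(PPh3)2 (5 mol%), CuI (10 mol%), Et3N/DMF (1:1), 65 °C, Ar
Reagents that add atoms: none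
Why: Sonogashira coupling, reliable here because aryl iodides undergo fast oxidative addition even when electron‑rich and flanked by two ortho substituents, and the ketone, MOM and benzyl groups are inert.

**Step 6**
Reactants: 7 1-[2-(benzyloxy)-3-(3-hydroxy-3-methylbut-1-yn-1-yl)-4-methoxy-6-(methoxymethoxy)phenyl]ethanone
Product: 9 1-[2-hydroxy-3-(3-hydroxy-3-methylbutyl)-4-methoxy-6-(methoxymethoxy)phenyl]ethanone, via saturated benzyl ether 8 (not isolated)
Conditions: H2 (1 atm), 10% Pd/C, EtOAc/EtOH (1:1), rt
Reagents that add atoms: none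
Why: Catalytic hydrogenation followed by hydrogenolysis on Pd/C saturates the alkyne and then cleaves the benzyl ether in one operation, while the aryl MOM ether, the hindered chelated aryl ketone and the tertiary alcohol survive the neutral conditions.

**Step 7**
Reactants: 9 1-[2-hydroxy-3-(3-hydroxy-3-methylbutyl)-4-methoxy-6-(methoxymethoxy)phenyl]ethanone + 10 benzaldehyde
Product: 12 (E)-1-[2-hydroxy-3-(3-hydroxy-3-methylbutyl)-4-methoxy-6-(methoxymethoxy)phenyl]-3-phenylprop-2-en-1-one, via β-hydroxy ketone aldol adduct 11 (not isolated)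
Conditions: PhCHO (1.5 equiv), 50% aq KOH, EtOH, 0 °C → rt, 48 h; then cold aq NH4Cl/AcOH to pH 6
Reagents that add atoms: none
Why: Claisen–Schmidt (crossed aldol) condensation in which the methyl ketone enolate adds to non‑enolisable benzaldehyde and the aldol dehydrates by E1cB to the conjugated E‑chalcone, forming the future C2–C3 bond and joining the A‑ring and B‑ring fragments (the basic medium and near‑neutral work‑up avoid acid‑induced chroman formation from the free phenol and tertiary alcohol).

**Step 8**
Reactants: 12 (E)-1-[2-hydroxy-3-(3-hydroxy-3-methylbutyl)-4-methoxy-6-(methoxymethoxy)phenyl]-3-phenylprop-2-en-1-one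
Product: 13 rac-8-(3-hydroxy-3-methylbutyl)-7-methoxy-5-(methoxymethoxy)-2-phenyl-2,3-dihydro-4H-chromen-4-one
Conditions: NaOAc (10 equiv), EtOH, reflux, 24 h
Reagents that add atoms: none
Why: Intramolecular oxa‑Michael addition of the only free phenol (the one next to the alkyl chain) can give only the 8‑substituted flavanone, and the 6'‑alkoxy group shifts the chalcone–flavanone equilibrium to the ring‑closed side; C2 is formed racemic at this stage.

**Step 9**
Reactants: 13 rac-8-(3-hydroxy-3-methylbutyl)-7-methoxy-5-(methoxymethoxy)-2-phenyl-2,3-dihydro-4H-chromen-4-one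
Product: 14 (2S)-8-(3-hydroxy-3-methylbutyl)-7-methoxy-5-(methoxymethoxy)-2-phenyl-2,3-dihydro-4H-chromen-4-one
Conditions: [Cp*RhCl((R,R)-TsDPEN)] (1 mol%), HCO2H/Et3N (5:2), EtOAc, 30 °C, to ca. 55% conversion (chiral HPLC, ≥98% ee of ketone); SiO2 separation; maximum yield 50%
Reagents that add atoms: none
Why: Noyori–Ikariya asymmetric transfer hydrogenation run as a kinetic resolution: the (R,R)‑catalyst forms 4R carbinols and flavanones reduce to 2,4‑cis alcohols, so the (2R)‑ketone is the matched, fast‑reacting enantiomer (it becomes the (2R,4R)‑flavan‑4‑ol) and the (2S)‑ketone is recovered with C2 untouched, so the 2S centre is selected here rather than created.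

**Step 10**
Reactants: 14 (2S)-8-(3-hydroxy-3-methylbutyl)-7-methoxy-5-(methoxymethoxy)-2-phenyl-2,3-dihydro-4H-chromen-4-one
Product: 15 (2S)-5-hydroxy-8-(3-hydroxy-3-methylbutyl)-7-methoxy-2-phenyl-2,3-dihydro-4H-chromen-4-one
Conditions: 3 M aq HCl/THF (1:3), 40 °C; pH 7 buffer work‑up, no base
Reagents that add atoms: none
Why: Acid‑catalysed acetal hydrolysis of the peri (5‑O) MOM group, which is activated by the neighbouring carbonyl and leaves in dilute aqueous acid; under these conditions the tertiary alcohol (water as co‑solvent, no free ortho phenol to trap a cation) and the C2 centre (which racemises by base‑induced ring opening) are stable.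

**Compound list**
1 | 1-(2,4,6-trihydroxyphenyl)ethanone (phloroacetophenone) | CC(=O)c1c(O)cc(O)cc1O | starting material
2 | 1-(2,6-dihydroxy-4-methoxyphenyl)ethanone | CC(=O)c1c(O)cc(OC)cc1O | intermediate
3 | 1-[2-hydroxy-4-methoxy-6-(methoxymethoxy)phenyl]ethanone | CC(=O)c1c(O)cc(OC)cc1OCOC | intermediate
4 | 1-[2-hydroxy-3-iodo-4-methoxy-6-(methoxymethoxy)phenyl]ethanone | CC(=O)c1c(O)c(I)c(OC)cc1OCOC | intermediate
5 | 1-[2-(benzyloxy)-3-iodo-4-methoxy-6-(methoxymethoxy)phenyl]ethanone | CC(=O)c1c(OCc2ccccc2)c(I)c(OC)cc1OCOC | intermediate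
6 | 2-methylbut-3-yn-2-ol | CC(C)(O)C#C | starting material
7 | 1-[2-(benzyloxy)-3-(3-hydroxy-3-methylbut-1-yn-1-yl)-4-methoxy-6-(methoxymethoxy)phenyl]ethanone | CC(=O)c1c(OCc2ccccc2)c(C#CC(C)(C)O)c(OC)cc1OCOC | intermediate
8 | 1-[2-(benzyloxy)-3-(3-hydroxy-3-methylbutyl)-4-methoxy-6-(methoxymethoxy)phenyl]ethanone | CC(=O)c1c(OCc2ccccc2)c(CCC(C)(C)O)c(OC)cc1OCOC | intermediate
9 | 1-[2-hydroxy-3-(3-hydroxy-3-methylbutyl)-4-methoxy-6-(methoxymethoxy)phenyl]ethanone | CC(=O)c1c(O)c(CCC(C)(C)O)c(OC)cc1OCOC | intermediate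
10 | benzaldehyde | O=Cc1ccccc1 | starting material
11 | rac-3-hydroxy-1-[2-hydroxy-3-(3-hydroxy-3-methylbutyl)-4-methoxy-6-(methoxymethoxy)phenyl]-3-phenylpropan-1-one | COCOc1cc(OC)c(CCC(C)(C)O)c(O)c1C(=O)CC(O)c1ccccc1 | intermediate
12 | (E)-1-[2-hydroxy-3-(3-hydroxy-3-methylbutyl)-4-methoxy-6-(methoxymethoxy)phenyl]-3-phenylprop-2-en-1-one | COCOc1cc(OC)c(CCC(C)(C)O)c(O)c1C(=O)/C=C/c1ccccc1 | intermediate
13 | rac-8-(3-hydroxy-3-methylbutyl)-7-methoxy-5-(methoxymethoxy)-2-phenyl-2,3-dihydro-4H-chromen-4-one | COc1cc(OCOC)c2c(c1CCC(C)(C)O)OC(c1ccccc1)CC2=O | intermediate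
14 | (2S)-8-(3-hydroxy-3-methylbutyl)-7-methoxy-5-(methoxymethoxy)-2-phenyl-2,3-dihydro-4H-chromen-4-one | COc1cc(OCOC)c2c(c1CCC(C)(C)O)O[C@H](c1ccccc1)CC2=O | intermediate
15 | (2S)-5-hydroxy-8-(3-hydroxy-3-methylbutyl)-7-methoxy-2-phenyl-2,3-dihydro-4H-chromen-4-one | COc1cc(O)c2c(c1CCC(C)(C)O)O[C@H](c1ccccc1)CC2=O | target

**Step count and weak points**
Total steps: 10. Longest linear sequence: 10 steps (1 → 15); 6 and 10 enter as single commercial inputs.

Most likely to fail, first: step 9. The selectivity factor of the resolution on a 5‑alkoxy‑8‑alkyl flavanone is unproven, the peri substituent may slow the reduction, and the yield cannot exceed 50%. The fallback creates C2 by catalytic asymmetric C–C bond formation instead of resolving; it sets out from 9 and comes back at 14. Ketone 9 is heated with DMF dimethyl acetal (toluene, 90 °C) to the enaminone (E)-3-(dimethylamino)-1-[2-hydroxy-3-(3-hydroxy-3-methylbutyl)-4-methoxy-6-(methoxymethoxy)phenyl]prop-2-en-1-one F1. This closes with loss of dimethylamine (AcOH, 60 °C) to the chromone 8-(3-hydroxy-3-methylbutyl)-7-methoxy-5-(methoxymethoxy)-4H-chromen-4-one F2. Rhodium‑catalysed asymmetric 1,4‑addition of phenylboronic acid ([Rh(OH)(cod)]2, an (S)‑configured electron‑poor MeO‑BIPHEP‑type bisphosphine, toluene/H2O, rt) then gives 14 directly. The enone‑face model that gives (S)‑3‑phenylcyclohexanone corresponds to 2S here, and the sense is confirmed by chiral HPLC.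

Second: step 3. Iodination could partly go para to the free phenol (C5, between OMe and OMOM) or run on to the di‑iodide. The fallback moves the regiochemical decision from C–I bond formation to O‑protection; it sets out from 2 and comes back at 4. The symmetric diol 2, whose two open ring positions are equivalent, is mono‑iodinated (same reagent, 1.0 equiv, 0 °C) to 1-(2,6-dihydroxy-3-iodo-4-methoxyphenyl)ethanone F3. MOMCl/i‑Pr2NEt (CH2Cl2, 0 °C) then alkylates the unhindered 6‑OH and leaves the OH wedged between iodine and acetyl, giving 4.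

Third: step 10. The Brønsted acid could dehydrate or solvolyse the tertiary alcohol, or erode ee, before the MOM group is fully gone. The fallback replaces hydrolysis by silyl exchange; it sets out from 14 and comes back at 15. TMSOTf/2,2'‑bipyridyl (CH2Cl2, 0 °C) converts the aryl MOM acetal into an aryl silyl ether without free acid and silylates the tertiary alcohol, giving (2S)-7-methoxy-8-[3-methyl-3-(trimethylsilyloxy)butyl]-2-phenyl-5-(trimethylsilyloxy)-2,3-dihydro-4H-chromen-4-one F4. Both O–Si bonds are then hydrolysed (citric acid, MeOH/H2O, rt) to 15.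

**Further compounds**
F1 | step 9 | (E)-3-(dimethylamino)-1-[2-hydroxy-3-(3-hydroxy-3-methylbutyl)-4-methoxy-6-(methoxymethoxy)phenyl]prop-2-en-1-one | CN(C)/C=C/C(=O)c1c(O)c(CCC(C)(C)O)c(OC)cc1OCOC
F2 | step 9 | 8-(3-hydroxy-3-methylbutyl)-7-methoxy-5-(methoxymethoxy)-4H-chromen-4-one | COc1cc(OCOC)c2c(c1CCC(C)(C)O)OC=CC2=O
F3 | step 3 | 1-(2,6-dihydroxy-3-iodo-4-methoxyphenyl)ethanone | CC(=O)c1c(O)c(I)c(OC)cc1O
F4 | step 10 | (2S)-7-methoxy-8-[3-methyl-3-(trimethylsilyloxy)butyl]-2-phenyl-5-(trimethylsilyloxy)-2,3-dihydro-4H-chromen-4-one | COc1cc(O[Si](C)(C)C)c2c(c1CCC(C)(C)O[Si](C)(C)C)O[C@H](c1ccccc1)CC2=O
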